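Second substrate loads the free catalyst at lower concentrations than starting material does: the half-load level (Michaelis constant), which is the back and onward rate constants over the forward one, is 0.379 M against 6.77 M.

common to all: starting material 2.0 M; free catalyst 10 mM; time 8.0 h
- Sunday's: second substrate 0.600 M
- Monday's: second substrate 0.800 M
- Tuesday's: second substrate 1.20 M
- Friday's: second substrate 2.00 M

* [target] at the end for Sunday's, Monday's, Tuesday's, Friday's, in this order
* how the row runs (rises, then falls / rises all the way / falls all the way / hardly changes / falls, then rises)

- a species is counted by the starting material in it: one homo dimer counts as two
- where a step has two of a species, its rate is k times that concentration squared, and two are used at each turn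
- "hardly changes" means that all values lie within two and a half points (for a concentration: within two and a half percent of the largest)
- run time (Sunday's): 8.0 h

    starting material + free catalyst ⇌ catalyst intermediate A (K1 = 0.84 M⁻¹, k1 = 0.0086 M⁻¹ s⁻¹)
    catalyst intermediate A → free catalyst + target (k2 = 0.048 s⁻¹)
    second substrate + free catalyst ⇌ catalyst intermediate B (K3 = 4.2 M⁻¹, k3 = 0.022 M⁻¹ s⁻¹)
    catalyst intermediate B → free catalyst + second product (k4 = 0.0031 s⁻¹)
    2 starting material → homo dimer (k5 = 4.4 × 10⁻⁸ M⁻¹ s⁻¹)
    free catalyst ⇌ dormant form (K6 = 16, k6 = 4.2 × 10⁻⁶ s⁻¹)

Turn the question round and ask what a flat row needs. Either the load of second substrate, its concentration over its half-load level, stays small beside the rest of the catalyst's account, or the reading comes long after starting material has run down. On the first count, Sunday's flask starts with a load of 1.58 against 1.30, which is not small.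

For the second count you need a clock, and I reckon it from one quantity. The mean free share is the part of the catalyst left free, one over one plus both substrate loads, with each load taken at the mean of its start and end. With the whole catalyst free, starting material would fall with a time constant of 3.92 h and second substrate with 3.40 h, each stretched by one over the share.

On Sunday's flask the share at the charge is 34.7%. Held for 8.0 h, it leaves 0.984 M of starting material and 0.265 M of second substrate, so the mean free share is 42.4%. The time constant of starting material then stands at 9.25 h, longer than the run, and my target is 1.16 M. The share is curved, so I check the mean: averaging the shares at start and end gives 44.5% and 1.19 M, which puts the error of the mean near 0.0300 M.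

The forecast gives 1.195 M, 1.067 M, 0.859 M and 0.604 M, a row that falls all the way, with Sunday's value above mine. Its ground: “More second substrate sequesters catalyst, so target falls throughout.”

The simulation gives 1.20 M, 1.07 M, 0.866 M and 0.611 M, a row that falls all the way.

Sunday's free catalyst read 44.6% at 4.00 h, beside my mean share of 42.4%. For Friday's flask the same steps start from 15.2% and give a mean share of 17.4% and 0.599 M of target; that flask read 17.7% at 4.00 h and ended at 0.611 M. Part of the reason the row falls is the binding of second substrate, and part is the early reading. With that binding taken away the shape turns and Friday's target is 1.63 M, and read at 80.0 h it is 1.99 M.

(The constants used here come from no measurement.)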